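Compound numbers are those of the steps and of the compound list at the end.

## Analysis of the target

Compound 17 is a flavonol: a 4H-chromen-4-one (rings A and C fused) that carries ring B, a 3,4-dioxygenated phenyl group, at C2. It has no stereocentre, so the whole problem is one of constitution. Of the five oxygen substituents (O3, O5, O7, O3', O4'), exactly two carry sulfate: O3 on ring C and O4' on ring B. O5, O7 and O3' stay free. The hydrogen sulfates are the sensitive groups. They hydrolyse under acid (the free acid form promotes its own cleavage), they do not tolerate Lewis acids, and they turn every later intermediate into a polar salt. Rings A and B are electron-rich and oxidisable once unprotected. The difficulty is therefore to tell O3 and O4' apart from three other phenolic oxygens of similar reactivity, and to unmask everything at the end without acid. That calls for two classes of protecting group placed already in the building blocks. The plan rests on C2: one carbon at the acyl oxidation level whose three skeletal bonds go to O1, to C3 and to C1' of ring B. It can therefore be supplied as carbon monoxide 10 between a ring A ketone that already holds O1, C3, O3 and C4 and a ring B aryl bromide.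

## Retrosynthetic reasoning

**17 back to 15.** The last bonds cut are the three benzyl C–O bonds at O5, O7 and O3'. Hydrogenolysis is neutral, and sulfate monoester anions do not react under it. Acid-labile or Lewis-acid-labile groups at these positions could not be removed after sulfation. The free acid 17 is generated from its salt 16 only at the very end.

**15 back to 14.** The two S–O bonds are cut next. In 14 only O3 and O4' are free, so the regiochemistry of sulfation is fixed by the protecting-group pattern and not by any preference of the sulfating agent. The forward step only has to run to completion at both oxygens.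

**14 back to 13.** The two methoxymethyl acetals at O3 and O4' are cut. They leave under dilute protic acid, which benzyl ethers survive, and they withstand the hot amidine base of the ring-forming step. This acid/hydrogenolysis pairing is what separates the two classes of oxygen.

**13 back to 6, 9 and 10.** All three bonds to C2 are cut: C1'–C2, C2–C3 and O1–C2. Cutting here, and not at C3–C4 or inside ring A, reduces the ring B partner to the aryl bromide 9 and lets C2 come from 10. Ketone 6 brings O3 with it, so no oxidation is needed after ring closure. The forward reaction must carbonylate 9, pass the aroyl group to the phenol oxygen of 6 (ester 11), move it to the α-carbon (diketone 12) and close ring C with loss of water.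

**6 back to 5, 2 and 1.** The acetal C–O bond of 6 is cut to the primary alcohol 5. The α C–O bond of 5 is cut to the methyl ketone 2, and the two benzyl ethers of 2 to 1. The α-oxygen is introduced through the doubly silylated enol ether 3, so that the phenol is masked during the oxidation. An oxidation of the free phenoxide ketone with a base-mediated iodine oxidant would instead let the phenoxide attack the activated α-carbon and close a five-membered ether ring. The forward steps rely twice on the low reactivity of the hydroxyl that is hydrogen-bonded to the ketone: once to stop benzylation at two groups, and once to direct acetal formation to the primary alcohol.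

**9 back to 8 and 7.** The acetal C–O bond is cut to phenol 8 and the C–Br bond to 7. The free hydroxyl of 7 directs the halogen para to itself, which is C1' of the target, with the benzyl ether already at the future O3'.

## Alternatives that were turned down

**Alternative 1:** This cuts C3–C4 and O1–C2. Ring A becomes an acyl donor, 5,7-bis(benzyloxy)-2,2-dimethyl-4H-1,3-benzodioxin-4-one A2. Ring B becomes a nucleophile, the lithium enolate of 2-(allyloxy)-1-[4-(allyloxy)-3-(benzyloxy)phenyl]ethan-1-one A3. In the forward key step the enolate opens A2 at its carbonyl, and acid closes O1–C2 with loss of water to give the flavonol diallyl ether A1.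
- For it: direct C-acylation of a ketone enolate by a salicylate acetonide is secure chemistry. It needs no pressure vessel, no transition metal and no O-to-C acyl shift. On certainty of the key step it is stronger than the chosen plan.
- Against it: both partners are expensive. A2 needs its own acetonide formation and benzylation. A3 needs a ring B acetophenone with differentiated phenols plus an α-oxygenation. The crowded carbonyl of A2 next to a benzyloxy group reacts slowly with a hindered α-alkoxy enolate, and the acidic diketone consumes a second equivalent of enolate. The allyl groups of A1 later need a separate zerovalent-palladium deallylation.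
- Comparison: the chosen plan reaches its ring B partner 9 in two steps and takes C2 from a gas, so it is about three steps shorter. It carries more risk in one step, and the stepwise acyl-transfer fallback for that step is close in spirit to this alternative.

**Alternative 2:** This cuts inside ring A at C4a–C5. An open-chain precursor, methyl (E)-9-[3-(benzyloxy)-4-(methoxymethoxy)phenyl]-3,5,7-trioxonon-8-enoate A5, is cyclised by Claisen condensation with a magnesium alkoxide to the chalcone A4.
- For it: it follows the biosynthetic logic. Ring A appears with its three hydroxyls and needs no preformed phloroglucinol unit and no gas under pressure.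
- Against it: ring A is the cheapest part of this target, since it is available as 1, so the plan spends its effort on the wrong ring. A5 is a labile poly-β-carbonyl chain that needs several steps of its own, and it can close by aldol or lactone formation instead. A4 lacks O3 and the O1–C2 bond. It therefore still needs selective protection of two of three ring A hydroxyls and an oxidative cyclisation. With an oxygen substituent flanking the ketone on ring A, that cyclisation tends to close the five-membered ring instead of the six-membered one.
- Comparison: it is longer and has several uncertain steps instead of one. The chosen plan arrives at the flavonol oxidation level directly because O3 is carried in 6.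

**Alternative 3:** This cuts C4–C4a and O1–C2. Unprotected phloroglucinol A8 is heated without solvent with the β-keto ester ethyl 3-[3-(benzyloxy)-4-(4-methoxybenzyloxy)phenyl]-2-(4-methoxybenzyloxy)-3-oxopropanoate A7 to give the 5,7-dihydroxyflavonol ether A6 in one operation.
- For it: it is the shortest assembly, and on step count it is stronger than the chosen plan. Ring A enters unprotected and symmetric. The chelated hydroxyl at O5 could stay free to the end.
- Against it: such thermal condensations need temperatures far above 200 °C. At those temperatures 4-methoxybenzyl ethers ionise in the presence of a nucleophile as strong as A8, and benzyl transfer to carbon is expected. First attack at the ester instead of the ketone gives a 4-arylcoumarin, and an α-alkoxy substituent does not obviously favour the chromone. After A6, O7 must still be benzylated selectively before sulfation.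
- Comparison: the chosen plan runs near 110 °C with base-stable protecting groups. Its bond-forming sequence (ester, then carbon acylation, then closure) allows only one constitution.

Key step: step 6

Remark on the chemistry: 17 is drawn as the free bis(hydrogen sulfate). Aryl hydrogen sulfates cleave under their own acidity, so the material is carried as its bis(triethylammonium) salt and protonated only in the last operation, cold and without concentration to dryness.

## Route

Step 1
Reactants: 1 1-(2,4,6-trihydroxyphenyl)ethan-1-one (2,4,6-trihydroxyacetophenone)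
Product: 2 1-[2,4-bis(benzyloxy)-6-hydroxyphenyl]ethan-1-one
Conditions: BnBr (2.1 equiv), K2CO3, DMF, 60 °C
Reagents that add atoms: benzyl bromide, BrCc1ccccc1
Why: Williamson ether synthesis; the para hydroxyl and one ortho hydroxyl are alkylated, and the remaining ortho hydroxyl is held in a hydrogen bond to the ketone and should resist the carbonate base, so alkylation stops at two groups.

Step 2
Reactants: 2 1-[2,4-bis(benzyloxy)-6-hydroxyphenyl]ethan-1-one
Product: 5 1-[2,4-bis(benzyloxy)-6-hydroxyphenyl]-2-hydroxyethan-1-one, via bis-silylated enol ether 3 (not isolated), via alpha-silyloxy ketone 4 (not isolated)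
Conditions: Me3SiOTf (2.3 equiv), Et3N, CH2Cl2, 0 °C; then mCPBA (1.05 equiv), CH2Cl2, −20 °C; then 1 M HCl, THF, rt
Reagents that add atoms: 3-chloroperoxybenzoic acid (mCPBA), O=C(OO)c1cccc(Cl)c1
Why: Rubottom oxidation; the silyl enol ether is epoxidised far faster than the arene, the silyloxy epoxide opens with 1,4-silyl shift to 4, and aqueous acid removes both silyl groups. Silylating the phenol in the same operation keeps it from attacking the activated α-carbon, and no stereocentre is formed.

Step 3
Reactants: 5 1-[2,4-bis(benzyloxy)-6-hydroxyphenyl]-2-hydroxyethan-1-one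
Product: 6 1-[2,4-bis(benzyloxy)-6-hydroxyphenyl]-2-(methoxymethoxy)ethan-1-one
Conditions: MOMCl (1.2 equiv), iPr2NEt, CH2Cl2, 0 °C to rt
Reagents that add atoms: chloromethyl methyl ether, COCCl
Why: O-alkylation of the neutral primary alcohol by the oxocarbenium-like chloromethyl ether under amine base (acetal formation); the phenol chelated to the ketone is a poor nucleophile under these conditions, the same bias that spares it in step 1.

Step 4
Reactants: 7 2-(benzyloxy)phenol
Product: 8 2-(benzyloxy)-4-bromophenol
Conditions: NBS (1.0 equiv), MeCN, 0 °C
Reagents that add atoms: N-bromosuccinimide, O=C1CCC(=O)N1Br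
Why: Electrophilic aromatic bromination; the free hydroxyl is a stronger activating group than the benzyl ether and should direct bromine to its para position, which is meta to the benzyloxy group as ring B requires.

Step 5
Reactants: 8 2-(benzyloxy)-4-bromophenol
Product: 9 2-(benzyloxy)-4-bromo-1-(methoxymethoxy)benzene
Conditions: NaH, MOMCl, DMF, 0 °C to rt
Reagents that add atoms: chloromethyl methyl ether, COCCl
Why: Williamson-type O-alkylation of the sodium phenoxide; the acetal masks O4' against aroylation in step 6 and is later removed together with the one at O3.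

Step 6
Reactants: 6 1-[2,4-bis(benzyloxy)-6-hydroxyphenyl]-2-(methoxymethoxy)ethan-1-one; 9 2-(benzyloxy)-4-bromo-1-(methoxymethoxy)benzene; 10 carbon monoxide
Product: 13 5,7-bis(benzyloxy)-2-[3-(benzyloxy)-4-(methoxymethoxy)phenyl]-3-(methoxymethoxy)-4H-chromen-4-one, via aryl ester 11 (not isolated), via 1,3-diketone 12 (not isolated)
Conditions: Pd(OAc)2 (5 mol %), Ph2P(CH2)4PPh2 (7.5 mol %), DBU (3 equiv), CO (10 bar), DMSO, 110 °C
Reagents that add atoms: none
Why: Zerovalent palladium, formed in the flask from Pd(OAc)2, should insert into the C–Br bond of 9, and migratory insertion of 10 gives an aroylpalladium bromide, which the DBU-generated phenoxide of 6 intercepts to give ester 11 (C1'–C2 and O–C2 formed) while the catalyst is released. DBU then enolises the α-(methoxymethoxy) ketone and the enolate takes the aroyl group from the neighbouring oxygen (Baker–Venkataraman O-to-C acyl shift, C2–C3 formed) to give 12. The freed phenoxide adds to the new ring B ketone in a 6-exo-trig closure of ring C (O1–C2), and the hemiketal loses water to give the pyranone. The closest known reaction type is the palladium-catalysed carbonylative flavone synthesis from aryl bromides and 2-hydroxyacetophenones, together with the classical base-mediated acyl shift of aroyloxy α-alkoxy acetophenones. No stereocentre results, since the sp3 carbon of 12 becomes C3 of the enone. Carbonylation has to outrun direct C–O coupling and ketone α-arylation, which CO pressure and the chelating diphosphine favour by making CO insertion faster than reductive elimination from the arylpalladium species. Site selectivity is built into the substrates: 6 has one free phenol and one enolisable carbon, 9 has no free hydroxyl, and 12 can only close to the six-membered ring. O3 is already present, so no oxidation is needed.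

Step 7
Reactants: 13 5,7-bis(benzyloxy)-2-[3-(benzyloxy)-4-(methoxymethoxy)phenyl]-3-(methoxymethoxy)-4H-chromen-4-one
Product: 14 5,7-bis(benzyloxy)-2-[3-(benzyloxy)-4-hydroxyphenyl]-3-hydroxy-4H-chromen-4-one
Conditions: HCl (1.25 M in MeOH), THF, 45 °C
Reagents that add atoms: none
Why: Acid-catalysed acetal exchange to methanol removes both methoxymethyl groups; the benzyl ethers, including the one at O5, should survive dilute protic acid, which leaves exactly O3 and O4' free.

Step 8
Reactants: 14 5,7-bis(benzyloxy)-2-[3-(benzyloxy)-4-hydroxyphenyl]-3-hydroxy-4H-chromen-4-one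
Product: 15 bis(triethylammonium) 5,7-bis(benzyloxy)-2-[3-(benzyloxy)-4-(sulfonatooxy)phenyl]-4-oxo-4H-chromen-3-yl sulfate
Conditions: SO3·NMe3 (8 equiv), Et3N, DMF, 60 °C
Reagents that add atoms: sulfur trioxide–trimethylamine complex, C[N+](C)(C)S(=O)(=O)[O-]; triethylamine, CCN(CC)CC
Why: O-sulfonation of the two ammonium oxyanions by the amine-bound sulfur trioxide; only O3 and O4' are free, so excess reagent can be used to force the less nucleophilic O3, and the product is kept as its ammonium salt under basic conditions.

Step 9
Reactants: 15 bis(triethylammonium) 5,7-bis(benzyloxy)-2-[3-(benzyloxy)-4-(sulfonatooxy)phenyl]-4-oxo-4H-chromen-3-yl sulfate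
Product: 17 2-[3-hydroxy-4-(sulfooxy)phenyl]-5,7-dihydroxy-4-oxo-4H-chromen-3-yl hydrogen sulfate (quercetin 3,4'-bissulfate), via bis(triethylammonium) quercetin 3,4'-bissulfate 16 (not isolated)
Conditions: H2 (1 atm), Pd/C (10 %), MeOH/THF, rt; then sulfonic acid cation-exchange resin (H+ form), H2O, 0 °C
Reagents that add atoms: none
Why: Catalytic hydrogenolysis cleaves the three aryl benzyl ethers under neutral conditions, to which sulfate monoester anions and the chromenone should be inert at atmospheric pressure if the reaction is stopped at full debenzylation. Cold proton exchange then gives the acid form drawn.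

## Compound list

1 | 1-(2,4,6-trihydroxyphenyl)ethan-1-one (2,4,6-trihydroxyacetophenone) | CC(=O)c1c(O)cc(O)cc1O | starting material
2 | 1-[2,4-bis(benzyloxy)-6-hydroxyphenyl]ethan-1-one | CC(=O)c1c(O)cc(OCc2ccccc2)cc1OCc1ccccc1 | intermediate
3 | {[3,5-bis(benzyloxy)-2-{1-[(trimethylsilyl)oxy]ethenyl}phenyl]oxy}(trimethyl)silane | C=C(O[Si](C)(C)C)c1c(O[Si](C)(C)C)cc(OCc2ccccc2)cc1OCc1ccccc1 | intermediate
4 | 1-{2,4-bis(benzyloxy)-6-[(trimethylsilyl)oxy]phenyl}-2-[(trimethylsilyl)oxy]ethan-1-one | C[Si](C)(C)OCC(=O)c1c(O[Si](C)(C)C)cc(OCc2ccccc2)cc1OCc1ccccc1 | intermediate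
5 | 1-[2,4-bis(benzyloxy)-6-hydroxyphenyl]-2-hydroxyethan-1-one | OCC(=O)c1c(O)cc(OCc2ccccc2)cc1OCc1ccccc1 | intermediate
6 | 1-[2,4-bis(benzyloxy)-6-hydroxyphenyl]-2-(methoxymethoxy)ethan-1-one | COCOCC(=O)c1c(O)cc(OCc2ccccc2)cc1OCc1ccccc1 | intermediate
7 | 2-(benzyloxy)phenol | Oc1ccccc1OCc1ccccc1 | starting material
8 | 2-(benzyloxy)-4-bromophenol | Oc1ccc(Br)cc1OCc1ccccc1 | intermediate
9 | 2-(benzyloxy)-4-bromo-1-(methoxymethoxy)benzene | COCOc1ccc(Br)cc1OCc1ccccc1 | intermediate
10 | carbon monoxide | [C-]#[O+] | starting material
11 | 3,5-bis(benzyloxy)-2-[(methoxymethoxy)acetyl]phenyl 3-(benzyloxy)-4-(methoxymethoxy)benzoate | COCOCC(=O)c1c(OC(=O)c2ccc(OCOC)c(OCc3ccccc3)c2)cc(OCc2ccccc2)cc1OCc1ccccc1 | intermediate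
12 | 1-[2,4-bis(benzyloxy)-6-hydroxyphenyl]-3-[3-(benzyloxy)-4-(methoxymethoxy)phenyl]-2-(methoxymethoxy)propane-1,3-dione (racemic, enolisable) | COCOC(C(=O)c1ccc(OCOC)c(OCc2ccccc2)c1)C(=O)c1c(O)cc(OCc2ccccc2)cc1OCc1ccccc1 | intermediate
13 | 5,7-bis(benzyloxy)-2-[3-(benzyloxy)-4-(methoxymethoxy)phenyl]-3-(methoxymethoxy)-4H-chromen-4-one | COCOc1c(-c2ccc(OCOC)c(OCc3ccccc3)c2)oc2cc(OCc3ccccc3)cc(OCc3ccccc3)c2c1=O | intermediate
14 | 5,7-bis(benzyloxy)-2-[3-(benzyloxy)-4-hydroxyphenyl]-3-hydroxy-4H-chromen-4-one | O=c1c(O)c(-c2ccc(O)c(OCc3ccccc3)c2)oc2cc(OCc3ccccc3)cc(OCc3ccccc3)c12 | intermediate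
15 | bis(triethylammonium) 5,7-bis(benzyloxy)-2-[3-(benzyloxy)-4-(sulfonatooxy)phenyl]-4-oxo-4H-chromen-3-yl sulfate | O=c1c(OS(=O)(=O)[O-])c(-c2ccc(OS(=O)(=O)[O-])c(OCc3ccccc3)c2)oc2cc(OCc3ccccc3)cc(OCc3ccccc3)c12.CC[NH+](CC)CC.CC[NH+](CC)CC | intermediate
16 | bis(triethylammonium) 2-[3-hydroxy-4-(sulfonatooxy)phenyl]-5,7-dihydroxy-4-oxo-4H-chromen-3-yl sulfate | O=c1c(OS(=O)(=O)[O-])c(-c2ccc(OS(=O)(=O)[O-])c(O)c2)oc2cc(O)cc(O)c12.CC[NH+](CC)CC.CC[NH+](CC)CC | intermediate
17 | 2-[3-hydroxy-4-(sulfooxy)phenyl]-5,7-dihydroxy-4-oxo-4H-chromen-3-yl hydrogen sulfate (quercetin 3,4'-bissulfate) | O=c1c(OS(=O)(=O)O)c(-c2ccc(OS(=O)(=O)O)c(O)c2)oc2cc(O)cc(O)c12 | target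

## Step count and least certain steps

Total: 9 steps. Longest linear sequence: 7 steps (1, 2, 3, 6, 7, 8, 9). The ring B branch (steps 4 and 5) joins at step 6.

**Step 6 (key step).** The cascade is most likely to stall after O-aroylation. The acyl shift onto an oxygen-substituted, more hindered α-carbon is slower than with a methyl ketone, and water released by any cyclisation can hydrolyse the waiting ester. Slow oxidative addition into the electron-rich C–Br bond also gives direct C–O coupling, α-arylation or acylation of DBU time to compete. The fallback sets out from 9 and 6 and separates the events. Bromine–lithium exchange of 9 (n-BuLi, THF, −78 °C) and quenching with CO2 should give 3-(benzyloxy)-4-(methoxymethoxy)benzoic acid F1. Carbodiimide coupling of F1 with the phenol of 6 (EDC·HCl, DMAP, CH2Cl2) gives 11, now isolated. LiN(SiMe3)2 in THF at −20 °C effects the acyl shift to 12, and NaOAc in AcOH at 80 °C closes and dehydrates it. The route is rejoined at 13.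

**Step 2.** The peracid may oxidise the very electron-rich arene in competition with the enol ether. The labile aryl silyl ether may also be lost before oxidation, so that the free phenol interferes. The fallback sets out from 2 and blocks the phenol with a robust group. Allyl bromide and K2CO3 in DMF give 1-[2,4-bis(benzyloxy)-6-(prop-2-en-1-yloxy)phenyl]ethan-1-one F2. Oxidation with PhI(OAc)2 and KOH in MeOH gives 2-[2,4-bis(benzyloxy)-6-(prop-2-en-1-yloxy)phenyl]-2,2-dimethoxyethan-1-ol F3, which aqueous HCl in THF hydrolyses to 1-[2,4-bis(benzyloxy)-6-(prop-2-en-1-yloxy)phenyl]-2-hydroxyethan-1-one F4. Allyl transfer to morpholine with Pd(PPh3)4 in THF frees the phenol, and the route is rejoined at 5.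

**Step 3.** The chelated phenol oxygen may be alkylated alongside the primary hydroxyl, giving mixtures. The fallback sets out from 5 and moves the differentiation from protection to deprotection. Excess MOMCl with iPr2NEt and NaI at 60 °C should alkylate both oxygens to 1-[2,4-bis(benzyloxy)-6-(methoxymethoxy)phenyl]-2-(methoxymethoxy)ethan-1-one F5. Brief treatment with HCl (0.1 M in MeOH) at 0 °C then removes only the aryl acetal ortho to the ketone, which is the more labile of the two. The route is rejoined at 6.

**Step 8.** Sulfation at O3 may stay incomplete, because its anion is delocalised into the pyranone and sits between ring B and the carbonyl. The 3-sulfate may also be lost on acidic supports during purification. The fallback sets out from 14 and uses a far more reactive electrophile that gives neutral diesters. 2,2,2-Trichloroethyl chlorosulfate with Et3N and DMAP in THF should give 5,7-bis(benzyloxy)-2-{3-(benzyloxy)-4-[(2,2,2-trichloroethoxy)sulfonyloxy]phenyl}-4-oxo-4H-chromen-3-yl 2,2,2-trichloroethyl sulfate F6, which can be chromatographed on silica. Pd/C with HCO2NH4 in MeOH then removes the trichloroethyl groups and the benzyl ethers in one operation to give diammonium 2-[3-hydroxy-4-(sulfonatooxy)phenyl]-5,7-dihydroxy-4-oxo-4H-chromen-3-yl sulfate F7. Cold proton exchange as in step 9 rejoins the route at 17.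

## Further compounds

F1 | step 6 | 3-(benzyloxy)-4-(methoxymethoxy)benzoic acid | O=C(O)c1ccc(OCOC)c(OCc2ccccc2)c1
F2 | step 2 | 1-[2,4-bis(benzyloxy)-6-(prop-2-en-1-yloxy)phenyl]ethan-1-one | CC(=O)c1c(OCC=C)cc(OCc2ccccc2)cc1OCc1ccccc1
F3 | step 2 | 2-[2,4-bis(benzyloxy)-6-(prop-2-en-1-yloxy)phenyl]-2,2-dimethoxyethan-1-ol | COC(CO)(OC)c1c(OCC=C)cc(OCc2ccccc2)cc1OCc1ccccc1
F4 | step 2 | 1-[2,4-bis(benzyloxy)-6-(prop-2-en-1-yloxy)phenyl]-2-hydroxyethan-1-one | OCC(=O)c1c(OCC=C)cc(OCc2ccccc2)cc1OCc1ccccc1
F5 | step 3 | 1-[2,4-bis(benzyloxy)-6-(methoxymethoxy)phenyl]-2-(methoxymethoxy)ethan-1-one | COCOCC(=O)c1c(OCOC)cc(OCc2ccccc2)cc1OCc1ccccc1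
F6 | step 8 | 5,7-bis(benzyloxy)-2-{3-(benzyloxy)-4-[(2,2,2-trichloroethoxy)sulfonyloxy]phenyl}-4-oxo-4H-chromen-3-yl 2,2,2-trichloroethyl sulfate | O=c1c(OS(=O)(=O)OCC(Cl)(Cl)Cl)c(-c2ccc(OS(=O)(=O)OCC(Cl)(Cl)Cl)c(OCc3ccccc3)c2)oc2cc(OCc3ccccc3)cc(OCc3ccccc3)c12
F7 | step 8 | diammonium 2-[3-hydroxy-4-(sulfonatooxy)phenyl]-5,7-dihydroxy-4-oxo-4H-chromen-3-yl sulfate | O=c1c(OS(=O)(=O)[O-])c(-c2ccc(OS(=O)(=O)[O-])c(O)c2)oc2cc(O)cc(O)c12.[NH4+].[NH4+]
A1 | alternative 1 | 3-(allyloxy)-2-[4-(allyloxy)-3-(benzyloxy)phenyl]-5,7-bis(benzyloxy)-4H-chromen-4-one | C=CCOc1c(-c2ccc(OCC=C)c(OCc3ccccc3)c2)oc2cc(OCc3ccccc3)cc(OCc3ccccc3)c2c1=O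
A2 | alternative 1 | 5,7-bis(benzyloxy)-2,2-dimethyl-4H-1,3-benzodioxin-4-one | CC1(C)OC(=O)c2c(OCc3ccccc3)cc(OCc3ccccc3)cc2O1
A3 | alternative 1 | 2-(allyloxy)-1-[4-(allyloxy)-3-(benzyloxy)phenyl]ethan-1-one | C=CCOCC(=O)c1ccc(OCC=C)c(OCc2ccccc2)c1
A4 | alternative 2 | (E)-3-[3-(benzyloxy)-4-(methoxymethoxy)phenyl]-1-(2,4,6-trihydroxyphenyl)prop-2-en-1-one | O=C(/C=C/c1ccc(OCOC)c(OCc2ccccc2)c1)c1c(O)cc(O)cc1O
A5 | alternative 2 | methyl (E)-9-[3-(benzyloxy)-4-(methoxymethoxy)phenyl]-3,5,7-trioxonon-8-enoate | COC(=O)CC(=O)CC(=O)CC(=O)/C=C/c1ccc(OCOC)c(OCc2ccccc2)c1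
A6 | alternative 3 | 2-[3-(benzyloxy)-4-(4-methoxybenzyloxy)phenyl]-5,7-dihydroxy-3-(4-methoxybenzyloxy)-4H-chromen-4-one | COc1ccc(COc2c(-c3ccc(OCc4ccc(OC)cc4)c(OCc4ccccc4)c3)oc3cc(O)cc(O)c3c2=O)cc1
A7 | alternative 3 | ethyl 3-[3-(benzyloxy)-4-(4-methoxybenzyloxy)phenyl]-2-(4-methoxybenzyloxy)-3-oxopropanoate (racemic) | CCOC(=O)C(OCc1ccc(OC)cc1)C(=O)c1ccc(OCc2ccc(OC)cc2)c(OCc2ccccc2)c1
A8 | alternative 3 | benzene-1,3,5-triol (phloroglucinol) | Oc1cc(O)cc(O)c1
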